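## Structural features

The target is a 2,3,4,5-tetrasubstituted tetrahydrofuran in which O1 lies between two benzylic carbons: C2 carries a 4-hydroxy-3,5-dimethoxyphenyl ring and C5 a 3,4,5-trimethoxyphenyl ring, while C3 and C4 each carry a hydroxymethyl group. The four stereocentres are contiguous, (2R,3S,4S,5R), and every neighbouring pair is trans, so the ring has the thermodynamically preferred all-trans arrangement. The two halves differ by a single O-methyl group, so a synthesis must tell two almost identical aryl groups apart while fixing the absolute configuration. The fragile elements are the two ring C–O bonds, both benzylic to electron-rich arenes, and the free phenol para to one of them. Acid can ionise these bonds, with epimerisation or capture of the cation by a neighbouring CH2OH, and hydrogenolysis can cleave them. The real difficulty is therefore the unsymmetrical, acid-free placement of four adjacent centres, not ring formation as such. The key step uses the C3–C4 bond and the exocyclic carbon on C3: the five-membered ring is treated as the contracted form of a 2,6-trans-diaryl tetrahydropyran-4-one whose carbonyl carbon, lying between the future C3 and C4, is pushed out of the ring to become the C3 carbinol carbon as C3 and C4 are joined. Because all-trans is also the most stable arrangement, the one centre the contraction leaves open (C3) can be settled by equilibration.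

## Logic of the disconnections

**18 ⇒ 17.** The two O–CH2Ph bonds are cut, one on the phenol oxygen and one on the oxygen of the C4 hydroxymethyl group. Both hydroxyls must be masked through organolithium, enolate, diazo-transfer and hydride chemistry, and one kind of group allows a single neutral unmasking with no acid near the ring ether. The gain is a precursor with only one free hydroxyl. The demand is that the hydrogenolysis removes unhindered O-benzyl groups faster than it attacks the benzylic ring C–O bonds.

**17 ⇒ 16.** No skeletal bond is cut; the C3 hydroxymethyl group is traced back to a methyl ester. The ester is what the ring contraction delivers, and being enolisable it lets C3 be corrected. The gain is that the two hydroxymethyl arms are different functions throughout and never have to be distinguished by protecting-group moves. The demand is a hydride reduction that leaves benzyl ethers and ring untouched.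

**16 ⇒ 13 (through 15 and 14).** The ring bond C3–C4 is cut; in exchange C4 is re-attached to the ester carbon, which re-enters the ring as a ketone carbonyl, and C3 receives a diazo group. The gain is a six-membered ring, in which the 2,6-trans and 5,6-trans relationships follow from ordinary half-chair stereocontrol; only three centres must then be made directly. The demands are a shift of the substituted ring carbon with retention, in preference to hydride shift and O–H insertion, and equilibration of the protonation-derived C3 centre, which is built into the same flask.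

**13 ⇒ 11 (through 12).** The C3=N2 bond is cut, leaving a plain ketone. The demand is activation at the C3 methylene and not at the C5 methine, whose enolisation would epimerise C5 or expel the β-benzyloxy group. Long-lived stabilised anions, which could open the ring by loss of the ring oxygen from C2, should also be kept short and cold. A kinetic, low-temperature acylation is therefore preferred to a thermodynamic formylation.

**11 ⇒ 5 + 6 + 7 (through 8, 9 and 10).** The C6–aryl bond and the C5–CH2 bond are cut. They sit on the β and α carbons of an enone, so one conjugate addition with trapping of the enolate makes both. The gain is three simple pieces, and the differentiation problem is solved because one aryl ring arrives as a nucleophile and the other was an electrophile. The demands are axial attack anti to the existing aryl group (2,6-trans) and C-alkylation anti to the new aryl group (5,6-trans) before the enolate can equilibrate.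

**5 ⇒ 2 + 3 (through 4).** The C2–C3 and O1–C6 bonds of the dihydropyranone are cut (hetero-Diels–Alder retron). The gain is one aromatic aldehyde and a commercial diene. This is the only step where absolute configuration must come from outside, so it demands high enantioface selectivity on an electron-rich aldehyde and a cyclisation that does not ionise the benzylic C–O bond.

**2 ⇒ 1.** The aryl O–CH2Ph bond is cut, because a free phenol would quench the organometallics and bind the Lewis acid. The gain is a commercial phenolic aldehyde; the only demand is clean O-alkylation.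

## Other disconnections considered

**Alternative 1:** The two exocyclic bonds C4–CH2 and C3–CH2 are cut, and the ring is read as a γ-lactone whose carbonyl carbon is the future C2.
- Forward key step: butenolide A1 would take up Grignard reagent A2 at C4 under CuBr·SMe2 catalysis, anti to the C5 aryl group, and the enolate would be alkylated at C3 by 7 to give lactone A3. Addition of the second aryl group as an organolithium, ionic reduction of the lactol, Tamao–Fleming oxidation of the C–Si bond and debenzylation would follow.
- In favour: two C–C bonds and two stereocentres form at once under substrate control, with no diazo compound and no light.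
- Against: A1 must be made enantiopure in its own sequence, and its benzylic, γ-acidic C5–H could racemise through the furanolate under the basic key step. The C2 aryl group and its configuration come last, through an oxocarbenium ion under a Lewis acid, which the benzylic ring ether tolerates least, and the sense of hydride delivery is not secured.
- Comparison: Alternative 1 is better in bonds formed per step and in reagent safety. The conjugate addition–alkylation is the same kind of reaction as step 3, so the two are equal there, and step count is about equal once A1 is included. The chosen plan is stronger in control of C2 and in how the two aryl rings are told apart.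

**Alternative 2:** The cut is at O1–C5 and C4–C5, so C5 with its aryl group comes from aldehyde A5 and the rest from silylpentenol A4.
- Forward key step: Me3SiOTf would condense the benzylic hydroxyl of A4 with A5 to an oxocarbenium ion; the allylsilane would attack through C4 with loss of silicon, closing the ring to the 4-vinyl compound A6. Oxidative cleavage of the vinyl group, reduction, desilylation and debenzylation would follow.
- In favour: it is the most convergent plan. Ring, two bonds and two stereocentres form in one step directly in the five-membered series, an envelope transition state with pseudo-equatorial substituents points to the all-trans product, and no azide or photochemistry is needed.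
- Against: A4 is a para-alkoxybenzylic alcohol that could ionise under Me3SiOTf instead of condensing, eroding C2 or eliminating. A 2-oxonia-Cope rearrangement is a second leak of stereochemical information. A4 needs two adjacent stereocentres and an (E)-allylsilane, some five to six steps. The vinyl group must be cleaved oxidatively beside two electron-rich arenes.
- Comparison: Alternative 2 is better in convergence and in what its key step achieves, since the chosen key step forms one bond and leaves its new centre to equilibration. The two are equal in ending on the thermodynamically preferred ring. Alternative 2 is weaker in acid exposure at the key step and longer overall (roughly ten to eleven steps against seven).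

**Alternative 3:** The cuts are O1–C2 and C3–C4: vinyl epoxide A7 supplies C4, C5 and O1, and arylidene malonate A8 supplies C2 and C3.
- Forward key step: zerovalent palladium from Pd2(dba)3 and a bisphosphine would open A7 to a π-allyl complex carrying a benzylic alkoxide. The alkoxide would add to the β-carbon of A8, and the malonate anion would close on the internal allyl carbon to give diester A9. Krapcho loss of one ester, cleavage and reduction of the vinyl group, ester reduction and debenzylation would follow.
- In favour: the ring-forming step is catalytic and convergent, and both partners are one or two steps from the aldehydes, so the route could be as short as the chosen one or shorter.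
- Against: only C5 is fixed beforehand (A7 must be enantiopure). C2 and C4 arise in a reversible oxa-Michael addition and an allylic alkylation through an equilibrating π-allyl complex, with nothing strong to enforce 2,5-trans and 4,5-trans. A8 is a weak acceptor, so isomerisation of the opened epoxide could compete. The hot, chloride-mediated ester loss invites β-elimination of the ring oxygen from C2.
- Comparison: Alternative 3 is equal or better in step economy and clearly better in convergence and in being catalytic. It is weaker in stereocontrol, since three centres hang on one step of uncertain diastereoselectivity, whereas each centre of the chosen plan has its own controlling element.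

Key step: step 5

Remark on numbering: pyranone compounds are numbered O1, C2 (benzyloxy-dimethoxyphenyl), C3, C4 (carbonyl), C5, C6 (trimethoxyphenyl); after the contraction the ring is numbered as in the target.

Remark (assumption): the catalyst from (R)-BINOL and Ti(OiPr)4 is assumed to deliver the diene to the Re face of aldehyde 2, as expected for aromatic aldehydes; if the sense were opposite, (S)-BINOL would be used.

## Route

Step 1
Reactants: 1 4-hydroxy-3,5-dimethoxybenzaldehyde (syringaldehyde)
Product: 2 4-(benzyloxy)-3,5-dimethoxybenzaldehyde
Conditions: BnBr, K2CO3, DMF, rt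
Reagents that add atoms: benzyl bromide, BrCc1ccccc1
Why: Williamson ether synthesis: the phenoxide, made more acidic by the para formyl group, is alkylated on oxygen by the benzylic bromide; no stereocentre is involved.

Step 2
Reactants: 2 4-(benzyloxy)-3,5-dimethoxybenzaldehyde; 3 (E)-1-methoxy-3-(trimethylsilyloxy)buta-1,3-diene
Product: 5 (2R)-2-[4-(benzyloxy)-3,5-dimethoxyphenyl]-2,3-dihydro-4H-pyran-4-one, via open-chain aldol adduct 4 (not isolated)
Conditions: (R)-BINOL (20 mol %), Ti(OiPr)4 (10 mol %), 4 Å MS, Et2O, −20 °C; then CF3CO2H, CH2Cl2, 0 °C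
Reagents that add atoms: none
Why: Catalytic enantioselective hetero-Diels–Alder reaction in its stepwise form (Mukaiyama aldol, then cyclisation): the BINOL-bound tetravalent titanium Lewis acid should expose the Re face of the aldehyde to the diene terminus, fixing C2 as R in 4, and acid then closes 4 by conjugate addition of the oxygen and loss of methanol. The 4-alkoxy group, twisted out of conjugation by its two ortho methoxy groups, should make the benzylic C–O bond less prone to acid ionisation than in a para-anisyl case.

Step 3
Reactants: 5 (2R)-2-[4-(benzyloxy)-3,5-dimethoxyphenyl]-2,3-dihydro-4H-pyran-4-one; 6 5-bromo-1,2,3-trimethoxybenzene; 7 benzyl chloromethyl ether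
Product: 11 (2R,5S,6R)-2-[4-(benzyloxy)-3,5-dimethoxyphenyl]-5-[(benzyloxy)methyl]-6-(3,4,5-trimethoxyphenyl)tetrahydro-4H-pyran-4-one, via aryllithium 8 (not isolated), via lithium diarylcuprate 9 (not isolated), via lithium enolate 10 (not isolated)
Conditions: 6, n-BuLi, THF, −78 °C; CuI, −78 to −40 °C; 5, −78 to −40 °C; then DMPU, 7, −78 to −20 °C; aq. NH4Cl
Reagents that add atoms: none
Why: Conjugate addition–enolate alkylation: cuprate 9 (monovalent copper) should add to C6 of the half-chair enone along the axial trajectory anti to the pseudo-equatorial C2 aryl group, giving the 2,6-trans enolate 10 with its double bond fixed toward C5. Chloromethyl ether 7, an activated SN2 electrophile, should then alkylate C5 from the face opposite the now pseudo-axial C6 aryl group (5,6-trans). DMPU loosens the enolate aggregate, and an excess of 7 allows for its consumption by residual arylcopper.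

Step 4
Reactants: 11 (2R,5S,6R)-2-[4-(benzyloxy)-3,5-dimethoxyphenyl]-5-[(benzyloxy)methyl]-6-(3,4,5-trimethoxyphenyl)tetrahydro-4H-pyran-4-one
Product: 13 (2S,5S,6R)-2-[4-(benzyloxy)-3,5-dimethoxyphenyl]-5-[(benzyloxy)methyl]-3-diazo-6-(3,4,5-trimethoxyphenyl)tetrahydro-4H-pyran-4-one, via trifluoroacetyl ketone 12 (not isolated)
Conditions: LiHMDS, THF, −78 °C; CF3CO2CH2CF3, −78 °C; aq. NH4Cl; then p-ABSA, Et3N, H2O (1 equiv), MeCN, rt
Reagents that add atoms: 4-acetamidobenzenesulfonyl azide (p-ABSA), CC(=O)Nc1ccc(cc1)S(=O)(=O)N=[N+]=[N-]
Why: Deacylative (detrifluoroacetylative) diazo transfer of the Regitz type: LiHMDS at −78 °C should deprotonate the unhindered C3 methylene and not the C5 methine, so C5 is neither epimerised nor exposed to β-elimination of benzyl oxide. Acylation gives 12, whose enolate attacks the sulfonyl azide and fragments to 13 with transfer of the trifluoroacetyl group to the sulfonamide nitrogen. The acetamido-substituted azide is chosen as the least hazardous common transfer reagent; no stereocentre is formed.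

Step 5
Reactants: 13 (2S,5S,6R)-2-[4-(benzyloxy)-3,5-dimethoxyphenyl]-5-[(benzyloxy)methyl]-3-diazo-6-(3,4,5-trimethoxyphenyl)tetrahydro-4H-pyran-4-one
Product: 16 methyl (2R,3R,4S,5R)-2-[4-(benzyloxy)-3,5-dimethoxyphenyl]-4-[(benzyloxy)methyl]-5-(3,4,5-trimethoxyphenyl)tetrahydrofuran-3-carboxylate, via ketene 14 (not isolated), via C3-epimeric ester 15 (not isolated)
Conditions: hν (>300 nm, Pyrex-filtered medium-pressure Hg lamp or 365 nm LEDs), degassed MeOH, 0 °C to rt; then lamp off, NaOMe (0.3 equiv), MeOH, rt; aq. NH4Cl
Reagents that add atoms: methanol, CO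
Why: Photochemical Wolff rearrangement used as a ring contraction: excitation of the diazo ketone, held s-Z by the ring, expels N2 while the ring carbon carrying the CH2OBn group shifts from the carbonyl carbon to the diazo carbon to give ketene 14; methanol adds to the ketene and the resulting ester enol is protonated at C3. The closest known reaction type is the photolytic Wolff ring contraction of cyclic α-diazo ketones in an alcohol, which converts carbocyclic and oxacyclic diazo ketones into the next smaller ring bearing an ester. The five-membered ring is therefore closed by a 1,2-carbon shift that forms the C3–C4 bond, not by an exo or endo cyclisation. The migrating carbon keeps its configuration, so the 2,6-trans and 5,6-trans relationships of 13 become 2,5-trans and 4,5-trans. The new C3 centre is first set by protonation from the face away from the C2 aryl group and the C4 side chain, which should favour the cis,cis ester 15; methoxide then equilibrates C3 through the ester enolate to 16, the only isomer in which the ester is anti to both neighbours. The step needs the carbon shift to win over a 1,2-hydride shift from C2–H and over O–H insertion into methanol: direct, metal-free irradiation of an s-Z-locked cyclic diazo ketone is where the concerted rearrangement should dominate, and only the group on the carbonyl carbon can migrate, so there is no regiochemical choice. Light above about 300 nm is absorbed by the diazo ketone and not by the alkoxyarenes or benzyl ethers.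

Step 6
Reactants: 16 methyl (2R,3R,4S,5R)-2-[4-(benzyloxy)-3,5-dimethoxyphenyl]-4-[(benzyloxy)methyl]-5-(3,4,5-trimethoxyphenyl)tetrahydrofuran-3-carboxylate
Product: 17 {(2R,3S,4S,5R)-2-[4-(benzyloxy)-3,5-dimethoxyphenyl]-4-[(benzyloxy)methyl]-5-(3,4,5-trimethoxyphenyl)tetrahydrofuran-3-yl}methanol
Conditions: LiAlH4, THF, 0 °C; aq. sodium potassium tartrate
Reagents that add atoms: none
Why: Hydride reduction of the ester to the primary alcohol; benzyl ethers, aryl ethers and the ring are inert to LiAlH4 at 0 °C, and C3 is already in its most stable configuration. The neutral tartrate work-up keeps acid away from the benzylic ring ether.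

Step 7
Reactants: 17 {(2R,3S,4S,5R)-2-[4-(benzyloxy)-3,5-dimethoxyphenyl]-4-[(benzyloxy)methyl]-5-(3,4,5-trimethoxyphenyl)tetrahydrofuran-3-yl}methanol
Product: 18 4-[(2R,3S,4S,5R)-3,4-bis(hydroxymethyl)-5-(3,4,5-trimethoxyphenyl)tetrahydrofuran-2-yl]-2,6-dimethoxyphenol
Conditions: H2 (1 atm), 10% Pd/C, EtOAc–EtOH, rt, stopped at full conversion
Reagents that add atoms: none
Why: Hydrogenolysis of benzyl ethers over palladium: the aryl benzyl ether and the unhindered primary alkyl benzyl ether, each with an unsubstituted phenyl ring that binds well to the metal, should cleave faster than the ring C–O bonds. Those bonds are secondary, flanked by ring substituents and attached to crowded trioxygenated arenes; the same selectivity allows O-debenzylation of C-aryl glycosides. A neutral medium, 1 atm and prompt stopping should keep the ring intact; no stereocentre is touched.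

## Compound list

1 | 4-hydroxy-3,5-dimethoxybenzaldehyde (syringaldehyde) | COc1cc(C=O)cc(OC)c1O | starting material
2 | 4-(benzyloxy)-3,5-dimethoxybenzaldehyde | COc1cc(C=O)cc(OC)c1OCc1ccccc1 | intermediate
3 | (E)-1-methoxy-3-(trimethylsilyloxy)buta-1,3-diene | CO/C=C/C(=C)O[Si](C)(C)C | starting material
4 | (1E,5R)-5-[4-(benzyloxy)-3,5-dimethoxyphenyl]-1-methoxy-5-(trimethylsilyloxy)pent-1-en-3-one (not isolated) | COc1cc([C@@H](CC(=O)/C=C/OC)O[Si](C)(C)C)cc(OC)c1OCc1ccccc1 | intermediate
5 | (2R)-2-[4-(benzyloxy)-3,5-dimethoxyphenyl]-2,3-dihydro-4H-pyran-4-one | COc1cc([C@@H]2OC=CC(=O)C2)cc(OC)c1OCc1ccccc1 | intermediate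
6 | 5-bromo-1,2,3-trimethoxybenzene | COc1cc(Br)cc(OC)c1OC | starting material
7 | benzyl chloromethyl ether | ClCOCc1ccccc1 | starting material
8 | (3,4,5-trimethoxyphenyl)lithium (not isolated) | [Li]c1cc(OC)c(OC)c(OC)c1 | intermediate
9 | lithium bis(3,4,5-trimethoxyphenyl)cuprate, Ar2CuLi, monovalent copper (not isolated) | [Li+].COc1cc([Cu-]c2cc(OC)c(OC)c(OC)c2)cc(OC)c1OC | intermediate
10 | lithium (2R,6R)-2-[4-(benzyloxy)-3,5-dimethoxyphenyl]-6-(3,4,5-trimethoxyphenyl)-3,6-dihydro-2H-pyran-4-olate, 2,6-trans (not isolated) | COc1cc([C@@H]2O[C@@H](c3cc(OC)c(OC)c(OC)c3)C=C(O[Li])C2)cc(OC)c1OCc1ccccc1 | intermediate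
11 | (2R,5S,6R)-2-[4-(benzyloxy)-3,5-dimethoxyphenyl]-5-[(benzyloxy)methyl]-6-(3,4,5-trimethoxyphenyl)tetrahydro-4H-pyran-4-one, 2,6-trans and 5,6-trans | COc1cc([C@@H]2O[C@@H](c3cc(OC)c(OC)c(OC)c3)[C@H](COCc4ccccc4)C(=O)C2)cc(OC)c1OCc1ccccc1 | intermediate
12 | 3-(trifluoroacetyl) derivative of 11, drawn as its ring enol, 2,6-trans and 5,6-trans (not isolated) | COc1cc([C@@H]2O[C@@H](c3cc(OC)c(OC)c(OC)c3)[C@H](COCc4ccccc4)C(O)=C2C(=O)C(F)(F)F)cc(OC)c1OCc1ccccc1 | intermediate
13 | (2S,5S,6R)-2-[4-(benzyloxy)-3,5-dimethoxyphenyl]-5-[(benzyloxy)methyl]-3-diazo-6-(3,4,5-trimethoxyphenyl)tetrahydro-4H-pyran-4-one, 2,6-trans and 5,6-trans (key-step precursor) | COc1cc([C@@H]2O[C@@H](c3cc(OC)c(OC)c(OC)c3)[C@H](COCc4ccccc4)C(=O)C2=[N+]=[N-])cc(OC)c1OCc1ccccc1 | intermediate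
14 | 2-[4-(benzyloxy)-3,5-dimethoxyphenyl]-4-[(benzyloxy)methyl]-3-(oxomethylidene)-5-(3,4,5-trimethoxyphenyl)tetrahydrofuran, 2,5-trans and 4,5-trans ketene (not isolated) | COc1cc([C@@H]2O[C@@H](c3cc(OC)c(OC)c(OC)c3)[C@H](COCc4ccccc4)C2=C=O)cc(OC)c1OCc1ccccc1 | intermediate
15 | methyl (2R,3S,4S,5R)-2-[4-(benzyloxy)-3,5-dimethoxyphenyl]-4-[(benzyloxy)methyl]-5-(3,4,5-trimethoxyphenyl)tetrahydrofuran-3-carboxylate, 2,3-cis and 3,4-cis (not isolated) | COc1cc([C@@H]2O[C@@H](c3cc(OC)c(OC)c(OC)c3)[C@H](COCc4ccccc4)[C@@H]2C(=O)OC)cc(OC)c1OCc1ccccc1 | intermediate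
16 | methyl (2R,3R,4S,5R)-2-[4-(benzyloxy)-3,5-dimethoxyphenyl]-4-[(benzyloxy)methyl]-5-(3,4,5-trimethoxyphenyl)tetrahydrofuran-3-carboxylate, all-trans (key-step product) | COc1cc([C@@H]2O[C@@H](c3cc(OC)c(OC)c(OC)c3)[C@H](COCc4ccccc4)[C@H]2C(=O)OC)cc(OC)c1OCc1ccccc1 | intermediate
17 | {(2R,3S,4S,5R)-2-[4-(benzyloxy)-3,5-dimethoxyphenyl]-4-[(benzyloxy)methyl]-5-(3,4,5-trimethoxyphenyl)tetrahydrofuran-3-yl}methanol, all-trans | COc1cc([C@@H]2O[C@@H](c3cc(OC)c(OC)c(OC)c3)[C@H](COCc4ccccc4)[C@H]2CO)cc(OC)c1OCc1ccccc1 | intermediate
18 | 4-[(2R,3S,4S,5R)-3,4-bis(hydroxymethyl)-5-(3,4,5-trimethoxyphenyl)tetrahydrofuran-2-yl]-2,6-dimethoxyphenol | COc1cc([C@@H]2O[C@@H](c3cc(OC)c(OC)c(OC)c3)[C@H](CO)[C@H]2CO)cc(OC)c1O | target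

## Step count and least certain steps

Total step count: 7. Longest linear sequence: 7 steps (1 to 18); fragments 3, 6 and 7 are commercial.

**Step 5 (key step).** The excited diazo ketone or carbene may be diverted into a 1,2-hydride migration from the benzylic C2–H or into O–H insertion with the solvent. In the base phase, the ring may open by β-elimination of the ring oxygen from the ester enolate. The fallback is a carbene-free semipinacol ring contraction that sets out from 11 and returns at 17. The kinetic enolate of 11 (LiHMDS, −78 °C) is hydroxylated with 2-(phenylsulfonyl)-3-phenyloxaziridine anti to the C2 aryl group to give the 3-hydroxy ketone F1, and MsCl/Et3N converts it into the mesylate F2. Hydride reduction of the ketone (NaBH4, MeOH, −20 °C, or a bulkier hydride if needed to place the hydroxyl trans to the mesylate) gives the trans hydroxy mesylate F3. With KOt-Bu in THF at 0 °C the alkoxide should drive the C4–C5 ring bond, antiperiplanar to the equatorial mesylate, to migrate to C3. This contracts the ring to the aldehyde F4, which the base brings to the all-trans form, and NaBH4 then reduces F4 to 17. This path depends on the diequatorial conformer reacting; the diaxial conformer would give an epoxide.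

**Step 3.** The copper-containing enolate aggregate may alkylate sluggishly or on oxygen, or proton transfer may move the enolate toward C3 before alkylation, with loss of regio- and stereocontrol. The fallback separates the two events; it sets out from 5 and returns at 11. The cuprate addition is run with Me3SiCl present to give the trimethylsilyl enol ether F5, which is isolated. MeLi in THF then regenerates the copper-free lithium enolate 10 regiospecifically, and 7 alkylates it at −78 °C.

**Step 4.** During the room-temperature azide stage the stabilised β-dicarbonyl anion may open the ring by β-elimination of the ring oxygen from C2 and re-close, eroding the 2,6-trans relationship; enolisation straying to C5 would cause loss of benzyl oxide. The fallback drops the acyl activating group; it sets out from 11 and returns at 13. The kinetic lithium enolate (LiHMDS, −78 °C) is treated directly with 4-nitrobenzenesulfonyl azide, whose triazene adduct fragments to the diazo ketone at low temperature. This is a known but less general transfer, and it makes no new isolable compound.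

**Step 7.** Hydrogenolytic opening of the ring at the electron-rich benzylic C–O bonds may compete with cleavage of the slower primary alkyl benzyl ether. The fallback removes the alkyl benzyl ether from the plan; it sets out from enolate 10 (generated as in step 3) and returns at 18.
- Enolate 10 is quenched at −78 °C with monomeric formaldehyde (from cracked paraformaldehyde) instead of 7, giving the hydroxymethyl ketone F6. TBSCl/imidazole converts it into the silyl ether F7.
- The operations of steps 4 to 6 are then applied: acylation to the trifluoroacetyl ketone F8 and diazo transfer to the diazo ketone F9; photolysis through the ketene F10 and the C3-epimeric ester F11 to the all-trans ester F12 after methoxide; and LiAlH4 reduction to the alcohol F13.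
- Bu4NF in THF frees the diol F14. A brief hydrogenolysis (H2, Pd/C, EtOAc), which now has only the fast-reacting aryl benzyl ether to cleave, gives 18.

## Further compounds

F1 | step 5 | 2-[4-(benzyloxy)-3,5-dimethoxyphenyl]-5-[(benzyloxy)methyl]-3-hydroxy-6-(3,4,5-trimethoxyphenyl)tetrahydro-4H-pyran-4-one, 2,3-trans, 2,6-trans, 5,6-trans | COc1cc([C@@H]2O[C@@H](c3cc(OC)c(OC)c(OC)c3)[C@H](COCc4ccccc4)C(=O)[C@H]2O)cc(OC)c1OCc1ccccc1
F2 | step 5 | methanesulfonate of F1 (3-mesyloxy ketone), same configuration | COc1cc([C@@H]2O[C@@H](c3cc(OC)c(OC)c(OC)c3)[C@H](COCc4ccccc4)C(=O)[C@H]2OS(C)(=O)=O)cc(OC)c1OCc1ccccc1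
F3 | step 5 | 2-[4-(benzyloxy)-3,5-dimethoxyphenyl]-5-[(benzyloxy)methyl]-4-hydroxy-6-(3,4,5-trimethoxyphenyl)tetrahydropyran-3-yl methanesulfonate, 3,4-trans, 2,3-trans, 2,6-trans, 5,6-trans | COc1cc([C@@H]2O[C@@H](c3cc(OC)c(OC)c(OC)c3)[C@H](COCc4ccccc4)[C@H](O)[C@H]2OS(C)(=O)=O)cc(OC)c1OCc1ccccc1
F4 | step 5 | all-trans 2-[4-(benzyloxy)-3,5-dimethoxyphenyl]-4-[(benzyloxy)methyl]-5-(3,4,5-trimethoxyphenyl)tetrahydrofuran-3-carbaldehyde | COc1cc([C@@H]2O[C@@H](c3cc(OC)c(OC)c(OC)c3)[C@H](COCc4ccccc4)[C@H]2C=O)cc(OC)c1OCc1ccccc1
F5 | step 3 | (2R,6R)-2-[4-(benzyloxy)-3,5-dimethoxyphenyl]-6-(3,4,5-trimethoxyphenyl)-4-(trimethylsilyloxy)-3,6-dihydro-2H-pyran, 2,6-trans | COc1cc([C@@H]2O[C@@H](c3cc(OC)c(OC)c(OC)c3)C=C(O[Si](C)(C)C)C2)cc(OC)c1OCc1ccccc1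
F0 | step 4 | none | none
F6 | step 7 | 2-[4-(benzyloxy)-3,5-dimethoxyphenyl]-5-(hydroxymethyl)-6-(3,4,5-trimethoxyphenyl)tetrahydro-4H-pyran-4-one, 2,6-trans, 5,6-trans | COc1cc([C@@H]2O[C@@H](c3cc(OC)c(OC)c(OC)c3)[C@H](CO)C(=O)C2)cc(OC)c1OCc1ccccc1
F7 | step 7 | tert-butyldimethylsilyl ether of F6 | COc1cc([C@@H]2O[C@@H](c3cc(OC)c(OC)c(OC)c3)[C@H](CO[Si](C)(C)C(C)(C)C)C(=O)C2)cc(OC)c1OCc1ccccc1
F8 | step 7 | 3-(trifluoroacetyl) derivative of F7, ring enol form | COc1cc([C@@H]2O[C@@H](c3cc(OC)c(OC)c(OC)c3)[C@H](CO[Si](C)(C)C(C)(C)C)C(O)=C2C(=O)C(F)(F)F)cc(OC)c1OCc1ccccc1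
F9 | step 7 | 3-diazo derivative of F7, 2,6-trans, 5,6-trans | COc1cc([C@@H]2O[C@@H](c3cc(OC)c(OC)c(OC)c3)[C@H](CO[Si](C)(C)C(C)(C)C)C(=O)C2=[N+]=[N-])cc(OC)c1OCc1ccccc1
F10 | step 7 | ring-contracted ketene from F9, 2,5-trans, 4,5-trans | COc1cc([C@@H]2O[C@@H](c3cc(OC)c(OC)c(OC)c3)[C@H](CO[Si](C)(C)C(C)(C)C)C2=C=O)cc(OC)c1OCc1ccccc1
F11 | step 7 | methyl 2-[4-(benzyloxy)-3,5-dimethoxyphenyl]-4-[(tert-butyldimethylsilyloxy)methyl]-5-(3,4,5-trimethoxyphenyl)tetrahydrofuran-3-carboxylate, 2,3-cis and 3,4-cis epimer | COc1cc([C@@H]2O[C@@H](c3cc(OC)c(OC)c(OC)c3)[C@H](CO[Si](C)(C)C(C)(C)C)[C@@H]2C(=O)OC)cc(OC)c1OCc1ccccc1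
F12 | step 7 | all-trans methyl 2-[4-(benzyloxy)-3,5-dimethoxyphenyl]-4-[(tert-butyldimethylsilyloxy)methyl]-5-(3,4,5-trimethoxyphenyl)tetrahydrofuran-3-carboxylate | COc1cc([C@@H]2O[C@@H](c3cc(OC)c(OC)c(OC)c3)[C@H](CO[Si](C)(C)C(C)(C)C)[C@H]2C(=O)OC)cc(OC)c1OCc1ccccc1
F13 | step 7 | all-trans {2-[4-(benzyloxy)-3,5-dimethoxyphenyl]-4-[(tert-butyldimethylsilyloxy)methyl]-5-(3,4,5-trimethoxyphenyl)tetrahydrofuran-3-yl}methanol | COc1cc([C@@H]2O[C@@H](c3cc(OC)c(OC)c(OC)c3)[C@H](CO[Si](C)(C)C(C)(C)C)[C@H]2CO)cc(OC)c1OCc1ccccc1
F14 | step 7 | [(2R,3S,4S,5R)-2-[4-(benzyloxy)-3,5-dimethoxyphenyl]-5-(3,4,5-trimethoxyphenyl)tetrahydrofuran-3,4-diyl]dimethanol | COc1cc([C@@H]2O[C@@H](c3cc(OC)c(OC)c(OC)c3)[C@H](CO)[C@H]2CO)cc(OC)c1OCc1ccccc1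
A1 | alternative 1 | (5R)-5-(3,4,5-trimethoxyphenyl)furan-2(5H)-one | O=C1O[C@@H](c2cc(OC)c(OC)c(OC)c2)C=C1
A2 | alternative 1 | [(isopropoxydimethylsilyl)methyl]magnesium chloride | CC(C)O[Si](C)(C)C[Mg]Cl
A3 | alternative 1 | trans,trans-3-[(benzyloxy)methyl]-4-[(isopropoxydimethylsilyl)methyl]-5-(3,4,5-trimethoxyphenyl)dihydrofuran-2(3H)-one | O=C2O[C@@H](c3cc(OC)c(OC)c(OC)c3)[C@H](C[Si](C)(C)OC(C)C)[C@H]2COCc4ccccc4
A4 | alternative 2 | (1R,2S,3E)-1-[4-(benzyloxy)-3,5-dimethoxyphenyl]-2-[(tert-butyldimethylsilyloxy)methyl]-5-(trimethylsilyl)pent-3-en-1-ol | COc1cc([C@H](O)[C@H](CO[Si](C)(C)C(C)(C)C)/C=C/C[Si](C)(C)C)cc(OC)c1OCc1ccccc1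
A5 | alternative 2 | 3,4,5-trimethoxybenzaldehyde | COc1cc(C=O)cc(OC)c1OC
A6 | alternative 2 | all-trans 2-[4-(benzyloxy)-3,5-dimethoxyphenyl]-3-[(tert-butyldimethylsilyloxy)methyl]-5-(3,4,5-trimethoxyphenyl)-4-vinyltetrahydrofuran | COc1cc([C@@H]2O[C@@H](c3cc(OC)c(OC)c(OC)c3)[C@H](C=C)[C@H]2CO[Si](C)(C)C(C)(C)C)cc(OC)c1OCc1ccccc1
A7 | alternative 3 | (2S,3S)-2-(3,4,5-trimethoxyphenyl)-3-vinyloxirane (trans) | C=C[C@@H]1O[C@H]1c1cc(OC)c(OC)c(OC)c1
A8 | alternative 3 | dimethyl 2-[4-(benzyloxy)-3,5-dimethoxybenzylidene]malonate | COC(=O)C(=Cc1cc(OC)c(OCc2ccccc2)c(OC)c1)C(=O)OC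
A9 | alternative 3 | dimethyl 2-[4-(benzyloxy)-3,5-dimethoxyphenyl]-5-(3,4,5-trimethoxyphenyl)-4-vinyltetrahydrofuran-3,3-dicarboxylate, 2,5-trans and 4,5-trans | COc1cc([C@@H]2O[C@@H](c3cc(OC)c(OC)c(OC)c3)[C@H](C=C)C2(C(=O)OC)C(=O)OC)cc(OC)c1OCc1ccccc1
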